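## Analysis of the target

The target 22 is a methylene-bridged dimer of (2S)-7-hydroxy-5-methoxyflavan: two 2-phenylchroman units joined by one CH2 group from C8 of unit A to C6 of unit B. Each benzo ring carries three oxygens in a 1,3,5 pattern (O1, 5-OMe, 7-OH), so every aromatic carbon is ortho or para to all three. In unit A the bridge lies between two oxygens (C7–O and C8a–O); in unit B it lies between the methoxy carbon C5 and C7. The only stereocentres are the two C2 carbons, both S, each benzylic and bonded to the ring oxygen O1. They are ten bonds apart, so neither can steer the other and both need the same external control. Sensitive features are the two free phenols on very electron-rich rings, the benzylic C2–O1 bonds (open to hydrogenolysis and to ionisation, which would racemise C2) and the doubly benzylic bridge CH2. The real difficulty is regiochemistry: two almost identical rings must be joined at non-equivalent carbons, and each needs a carbon substituent at C4a and a differentiated pair of oxygens, in rings where electrophilic substitution barely discriminates. The strategy rests on C2 being the carbon attached to O1: both O1–C2 bonds can be made by enantioselective allylic etherification of the two C8a phenols of a preformed core, and the vinyl group delivered with each stereocentre then closes C3=C4 onto a vinyl group at C4a.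

## Retrosynthetic reasoning

22 ⇐ 21 ⇐ 20. The last two operations only adjust protection and oxidation level. The 7-hydroxyls stay as benzyl ethers (21) until the end because they must be inert to base, iridium and ruthenium. The C3–C4 single bonds go back to the C3=C4 double bonds of the bis(2H-chromene) 20. Reduction must come before debenzylation and must be metal-free: in 20 the C2–O1 bond is allylic as well as benzylic and would be cleaved by hydrogen on palladium, whereas after saturation it is only benzylic.

20 ⇐ 19. Both C3=C4 bonds are cut. Each half of 19 then holds a styrene-type vinyl group on C4a and the vinyl group of a 1-phenylallyl ether on O1, set up for a six-membered ring-closing metathesis. The gain is that the rings close through a C=C bond formation that cannot touch C2.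

19 ⇐ 15 + 17 (key disconnection). Both O1–C2 bonds are cut, leading to the divinyl bisphenol 15 and two molecules of the achiral carbonate 17. Cutting here creates the stereocentre in the same event as the C–O bond, uses one catalyst for two identical electrophilic partners, and leaves the alkene needed for the next step. A halogen at C4a as a placeholder for the vinyl group was considered and set aside. Its later vinylation would need zerovalent palladium in the presence of 1-phenylallyl aryl ethers, which such a metal ionises, and an ortho-halophenoxide is also a weaker nucleophile and a better leaving group. The vinyl groups are therefore in place before the etherification. The forward reaction must give branched attack, one allyl face twice, O- rather than C-allylation, and must reach the crowded unit A phenoxide.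

15 ⇐ 14 ⇐ 13 ⇐ 12. The vinyl groups come from formyl groups by methylenation. The formyl groups also solve the oxygen problem. In the tetraphenol 13 each C8a hydroxyl is hydrogen-bonded to the neighbouring formyl group, while each C7 hydroxyl is para to formyl, free and more acidic, so benzylation goes to C7 in both rings and gives 14. All four acetal protecting groups of 12 can therefore be removed together.

12 ⇐ 10 ⇐ 9 ⇐ 7 + 5. The formyl groups come from aryl bromides by halogen–lithium exchange on the diarylmethane 10. The bridge is cut at the CH2–C6 bond of unit B: an aryllithium from the symmetric dibromide 7 adds to aldehyde 5, and the carbinol 9 is deoxygenated. Ring B enters as a symmetric dibromide, so whichever bromine is exchanged, the bridge ends between OMe and O and the other bromine sits at C4a. Ring A enters with the bridge carbon already between its two oxygens. No substitution on the assembled core is needed, which matters because in unit B both C4a and C8 are ortho to the C8a oxygen and could not be told apart.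

5 ⇐ 4 ⇐ 2 ⇐ 1 and 7 ⇐ 6 ⇐ 1. Aldehyde 4 arises by directed lithiation of 2 between its two acetal ethers; its two free ring carbons are equivalent, so monobromination gives only 5. Dibromide 7 arises from 1 by bromination para to each free hydroxyl (6) and protection. Both rings thus come from 1, and symmetry decides every regiochemical question.

17 ⇐ 16. The carbonate is the methoxycarbonyl derivative of cinnamyl alcohol 16.

## Alternatives that were turned down

Alternative 1: The C3=C4 bonds are disconnected and the stereocentres are bought. A core with a phosphonium group on each future C4 carbon (bis-phosphonium salt A3) would be deprotonated twice by a potassium amide base and condensed with two equivalents of the (S)-α-silyloxy aldehyde A2 to give the bis-alkene A1. Alkene geometry would not matter, since hydrogenation follows; unmasking of the C8a phenols and the carbinols and a double Mitsunobu closure with inversion would then form O1–C2. In its favour, no asymmetric catalysis is needed and the key step has no selectivity to achieve. Against it, the α-hydrogen of A2 is benzylic, α-oxygenated and α to a formyl group, so it is likely to epimerise under the basic ylide. The ring closure is a displacement at a secondary benzylic carbinol, done twice, where partial ionisation erodes configuration. A3 needs benzylic halides of 2,6-dioxygenated arenes, which ionise readily. Five operations follow the key step (hydrogenation, two deprotections, closure, debenzylation) against three here. This alternative is stronger in that the configuration is purchased rather than induced. The chosen route forms each stereocentre and its O1–C2 bond in one catalytic event and never exposes C2 to a substitution or an enolisable neighbour.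

Alternative 2: The benzene ring of unit A is itself disconnected (C8–C8a and C6–C7). In a Danheiser benzannulation, heating the cyclobutenone A5 with the siloxyalkyne A6, which already carries the complete unit B, would give the pentasubstituted phenol A4. The cascade is a four-electron ring opening, a ketene–alkyne [2+2] addition, a second ring opening, a six-electron closure and tautomerisation. In its favour, and stronger than the chosen route on this point, the cascade fixes every substituent of ring A by connectivity and delivers the C8a hydroxyl free with C7–O silylated. Against it, the route is strongly linear. A finished enantiopure unit B, with its own C6 regiochemistry problem, must first be made and converted into a sensitive siloxyalkyne. A5 needs a separate asymmetric synthesis of its side chain. The two stereocentres come from two unrelated sequences, and the pyran ring of unit A must still be closed by displacement at the benzylic carbinol. The chosen route answers the same regiochemistry with symmetric resorcinol intermediates in far fewer steps and sets both stereocentres in one operation.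

Alternative 3: The C2–phenyl bonds are disconnected. Phenylboronic acid A9 would add to C2 of both pyranone rings of the methylene-bridged bis-chromone A8 under a cationic divalent palladium catalyst with a chiral pyridine–oxazoline ligand, giving the bis-flavanone A7. In its favour, it is a catalytic double asymmetric step like the chosen one, and its substrate is more robust than the vinylphenol 15. Against it, both C4 carbonyl groups must afterwards be removed (reduction and benzylic deoxygenation, at least two more steps). Until then C2 is β to a ketone and can be lost by reversible retro-oxa-Michael ring opening under acid or base. The electron-rich 5,7-dioxygenated chromones are poor acceptors, and A8 needs the same regiodefined core plus two annulated pyranones. The chosen route needs no deoxygenation, and its stereocentres are never β to a carbonyl group.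

Key step: step 13

Assumption: the (Sa,S,S) enantiomer of O,O'-(1,1'-binaphthalene-2,2'-diyl) N,N-bis(1-phenylethyl)phosphoramidite (L*) is taken to give the (S)-configured 1-phenylallyl aryl ethers; should the sense of induction be the opposite, the (Ra,R,R) ligand is used and nothing else changes.

## Route

Step 1
Reactants: 1 5-methoxyresorcinol
Product: 2 1-methoxy-3,5-bis(methoxymethoxy)benzene
Conditions: MOMCl (2.5 equiv), i-Pr2NEt (3 equiv), CH2Cl2, 0 °C to rt
Reagents that add atoms: chloromethyl methyl ether, COCCl
Why: Williamson-type O-alkylation of both phenols; the methoxymethyl ethers are chosen because they direct the lithiation of step 2 and the lithium chemistry of steps 6 and 8.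

Step 2
Reactants: 2 1-methoxy-3,5-bis(methoxymethoxy)benzene
Product: 4 4-methoxy-2,6-bis(methoxymethoxy)benzaldehyde, via aryllithium 3 (not isolated)
Conditions: n-BuLi (1.1 equiv), THF, 0 °C, 1 h; DMF (2 equiv), 0 °C to rt; H2O
Reagents that add atoms: N,N-dimethylformamide, CN(C)C=O
Why: Directed ortho-metalation followed by formylation; the hydrogen between the two acetal ethers is acidified and coordinated from both sides, so lithiation should occur there and not next to the methoxy group, which places the future bridge carbon between the two oxygens of ring A.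

Step 3
Reactants: 4 4-methoxy-2,6-bis(methoxymethoxy)benzaldehyde
Product: 5 3-bromo-4-methoxy-2,6-bis(methoxymethoxy)benzaldehyde
Conditions: NBS (1.0 equiv), MeCN, 0 °C
Reagents that add atoms: N-bromosuccinimide, O=C1CCC(=O)N1Br
Why: Electrophilic aromatic bromination; the two free ring carbons of 4 are equivalent by symmetry, so the monobromide is a single regioisomer, and the first bromine deactivates the ring towards a second.

Step 4
Reactants: 1 5-methoxyresorcinol
Product: 6 4,6-dibromo-5-methoxybenzene-1,3-diol
Conditions: NBS (2.0 equiv), MeCN, -30 to 0 °C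
Reagents that add atoms: N-bromosuccinimide, O=C1CCC(=O)N1Br
Why: Twofold electrophilic bromination; C4 and C6 are each para to one free hydroxyl and ortho to the other, the pattern that directs the dibromination of resorcinol and the C-acylation of 1, whereas C2 is para only to the weaker methoxy donor. The symmetric 4,6-isomer is therefore expected as the main product.

Step 5
Reactants: 6 4,6-dibromo-5-methoxybenzene-1,3-diol
Product: 7 2,4-dibromo-3-methoxy-1,5-bis(methoxymethoxy)benzene
Conditions: MOMCl (2.5 equiv), i-Pr2NEt (3 equiv), CH2Cl2, 0 °C to rt
Reagents that add atoms: chloromethyl methyl ether, COCCl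
Why: Williamson-type O-alkylation of the two acidic ortho-bromophenols; the acetal ethers tolerate the organolithium steps and will stabilise the neighbouring aryllithium by chelation.

Step 6
Reactants: 7 2,4-dibromo-3-methoxy-1,5-bis(methoxymethoxy)benzene; 5 3-bromo-4-methoxy-2,6-bis(methoxymethoxy)benzaldehyde
Product: 9 (±)-(3-bromo-2-methoxy-4,6-bis(methoxymethoxy)phenyl)(3-bromo-4-methoxy-2,6-bis(methoxymethoxy)phenyl)methanol, via aryllithium 8 (not isolated)
Conditions: 7, n-BuLi (1.0 equiv), THF, -78 °C, 20 min; then 5 in THF, -78 to -30 °C; H2O
Reagents that add atoms: none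
Why: Bromine–lithium exchange followed by 1,2-addition of the aryllithium to the aldehyde; the two bromines of 7 are equivalent, so the bridge carbon ends between OMe and an acetal ether of ring B whichever is exchanged, and the remaining bromine is meta to lithium, so no aryne can form. Addition to the formyl group is faster than exchange with the aryl bromide of 5; the new carbinol centre is racemic and is removed in step 7.

Step 7
Reactants: 9 (±)-(3-bromo-2-methoxy-4,6-bis(methoxymethoxy)phenyl)(3-bromo-4-methoxy-2,6-bis(methoxymethoxy)phenyl)methanol
Product: 10 (3-bromo-2-methoxy-4,6-bis(methoxymethoxy)phenyl)(3-bromo-4-methoxy-2,6-bis(methoxymethoxy)phenyl)methane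
Conditions: Et3SiH (4 equiv), CF3CO2H (1.5 equiv), CH2Cl2, -40 to 0 °C; NaHCO3 quench
Reagents that add atoms: none
Why: Ionic hydrogenation; the carbinol flanked by two trioxygenated rings ionises with little acid at low temperature and the diarylmethyl cation is trapped by hydride from the silane. The short cold exposure should leave the acetal ethers intact, and the aryl bromides, which rule out hydrogenolysis over a metal, are inert.

Step 8
Reactants: 10 (3-bromo-2-methoxy-4,6-bis(methoxymethoxy)phenyl)(3-bromo-4-methoxy-2,6-bis(methoxymethoxy)phenyl)methane
Product: 12 (3-formyl-2-methoxy-4,6-bis(methoxymethoxy)phenyl)(3-formyl-4-methoxy-2,6-bis(methoxymethoxy)phenyl)methane, via dilithio species 11 (not isolated)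
Conditions: t-BuLi (4.4 equiv), THF, -78 °C, 15 min; DMF (6 equiv), -78 to 0 °C; H2O
Reagents that add atoms: N,N-dimethylformamide, CN(C)C=O
Why: Double bromine–lithium exchange and formylation; at -78 °C exchange is much faster than deprotonation of the bridge CH2, and each aryllithium is held by its OMe and acetal neighbours. The formyl carbons become C4 of both units and sit ortho to the future O1 oxygens.

Step 9
Reactants: 12 (3-formyl-2-methoxy-4,6-bis(methoxymethoxy)phenyl)(3-formyl-4-methoxy-2,6-bis(methoxymethoxy)phenyl)methane
Product: 13 (3-formyl-4,6-dihydroxy-2-methoxyphenyl)(3-formyl-2,6-dihydroxy-4-methoxyphenyl)methane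
Conditions: HCl (3 M aq.), MeOH/THF, 45 °C
Reagents that add atoms: none
Why: Acid-catalysed acetal cleavage (transacetalisation to methanol) of all four methoxymethyl ethers; the formyl groups lower the ring electron density enough to protect the bridge from acid-induced scrambling.

Step 10
Reactants: 13 (3-formyl-4,6-dihydroxy-2-methoxyphenyl)(3-formyl-2,6-dihydroxy-4-methoxyphenyl)methane
Product: 14 (6-benzyloxy-3-formyl-4-hydroxy-2-methoxyphenyl)(6-benzyloxy-3-formyl-2-hydroxy-4-methoxyphenyl)methane
Conditions: BnBr (2.1 equiv), K2CO3 (2.2 equiv), acetone, 45 °C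
Reagents that add atoms: benzyl bromide, BrCc1ccccc1
Why: Chelation-controlled selective Williamson etherification; in each ring the C8a hydroxyl is hydrogen-bonded to the adjacent formyl group and stays, while the C7 hydroxyl, para to formyl, is free and more acidic and is benzylated. This is the step that tells the two oxygens of each ring apart.

Step 11
Reactants: 14 (6-benzyloxy-3-formyl-4-hydroxy-2-methoxyphenyl)(6-benzyloxy-3-formyl-2-hydroxy-4-methoxyphenyl)methane
Product: 15 (6-benzyloxy-4-hydroxy-2-methoxy-3-vinylphenyl)(6-benzyloxy-2-hydroxy-4-methoxy-3-vinylphenyl)methane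
Conditions: Ph3PCH3Br (6 equiv), KOt-Bu (5.8 equiv), THF, 0 to 40 °C; NH4Cl work-up, Et3N-deactivated silica, product kept cold
Reagents that add atoms: methyltriphenylphosphonium bromide, C[P+](c1ccccc1)(c1ccccc1)c1ccccc1.[Br-]
Why: Wittig methylenation of both aldehydes; two equivalents of ylide serve as base for the phenols, and the unstabilised ylide is reactive enough for the phenoxide-bearing formyl groups. Acid is avoided in the work-up because electron-rich ortho-vinylphenols oligomerise on protonation.

Step 12
Reactants: 16 (E)-cinnamyl alcohol
Product: 17 methyl (E)-cinnamyl carbonate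
Conditions: ClCO2Me (1.3 equiv), pyridine (1.5 equiv), CH2Cl2, 0 °C
Reagents that add atoms: methyl chloroformate, COC(=O)Cl
Why: O-acylation of the allylic alcohol to the carbonate; the alkene geometry is not touched.

Step 13
Reactants: 15 (6-benzyloxy-4-hydroxy-2-methoxy-3-vinylphenyl)(6-benzyloxy-2-hydroxy-4-methoxy-3-vinylphenyl)methane; 17 methyl (E)-cinnamyl carbonate
Product: 19 (6-benzyloxy-2-methoxy-4-[(S)-1-phenylallyloxy]-3-vinylphenyl)(6-benzyloxy-4-methoxy-2-[(S)-1-phenylallyloxy]-3-vinylphenyl)methane, via dilithium bis(phenoxide) 18 (not isolated)
Conditions: [Ir(cod)Cl]2 (4 mol%), L* (8 mol%), n-PrNH2, THF, 50 °C, 30 min, then volatiles removed; 15, LiN(SiMe3)2 (2.05 equiv), THF, 0 °C; 17 (3 equiv), THF, 25 to 50 °C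
Reagents that add atoms: none
Why: Iridium-catalysed asymmetric allylic etherification; the closest known reaction type is the branched-selective O-allylation of lithium and sodium phenoxides, ortho-alkenylphenoxides included, with cinnamyl carbonates. The cyclometalated monovalent iridium phosphoramidite complex ionises 17 with loss of methyl carbonate (which gives CO2 and methoxide) to a trivalent η3-(1-phenylallyl)iridium species. Each phenoxide of 18 then attacks from outside the coordination sphere, anti to the metal, at the phenyl-bearing allyl terminus; this forms O1–C2 of unit A and of unit B and leaves a vinyl group on each new stereocentre. No ring closes in this step. Both stereocentres are set by the chiral ligand, which fixes the allyl face open to the nucleophile, so (S) is expected at each carbon independently of the distant second unit; the twofold reaction should raise the enantiomeric purity of the main (S,S) isomer at the cost of a little (R,S) diastereomer. The step needs branched over linear attack, O- over C-allylation and reaction at both phenols: the aryl group of the allyl unit directs attack to the substituted terminus under iridium, the lithium counter-ion in THF keeps the phenoxide an oxygen nucleophile, and the electron-rich phenoxides are poor leaving groups, so the ethers should not re-ionise. The unit A phenoxide, flanked by the vinyl group and the bridge, is the slower site and sets the reaction time and the excess of 17.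

Step 14
Reactants: 19 (6-benzyloxy-2-methoxy-4-[(S)-1-phenylallyloxy]-3-vinylphenyl)(6-benzyloxy-4-methoxy-2-[(S)-1-phenylallyloxy]-3-vinylphenyl)methane
Product: 20 (2S)-7-benzyloxy-8-{[(2S)-7-benzyloxy-5-methoxy-2-phenyl-2H-chromen-6-yl]methyl}-5-methoxy-2-phenyl-2H-chromene
Conditions: second-generation Grubbs catalyst RuCl2(=CHPh)(PCy3)(H2IMes) (2 × 5 mol%), 1,4-benzoquinone (10 mol%), CH2Cl2 (5 mM), 40 °C, dark
Reagents that add atoms: none
Why: Double ring-closing metathesis; in each half the aryl vinyl group and the vinyl group of the allyl ether close the six-membered pyran ring (C3=C4) with loss of ethene, far faster than any cross-metathesis between the halves. C2 is not involved, and benzoquinone suppresses ruthenium hydride isomerisation of the allyl ether, which would destroy the stereocentre.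

Step 15
Reactants: 20 (2S)-7-benzyloxy-8-{[(2S)-7-benzyloxy-5-methoxy-2-phenyl-2H-chromen-6-yl]methyl}-5-methoxy-2-phenyl-2H-chromene
Product: 21 (2S)-7-benzyloxy-8-{[(2S)-7-benzyloxy-5-methoxy-2-phenylchroman-6-yl]methyl}-5-methoxy-2-phenylchroman
Conditions: 2-nitrobenzenesulfonohydrazide (10 equiv), Et3N, CH2Cl2, rt, dark
Reagents that add atoms: none
Why: Diimide reduction; concerted syn transfer of two hydrogens to each C3=C4 bond without a metal, so the allylic and benzylic C2–O1 bonds and the benzyl ethers are untouched. Room temperature and darkness avoid electrocyclic opening of the 2H-chromene, which would racemise C2.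

Step 16
Reactants: 21 (2S)-7-benzyloxy-8-{[(2S)-7-benzyloxy-5-methoxy-2-phenylchroman-6-yl]methyl}-5-methoxy-2-phenylchroman
Product: 22 (2S)-8-{[(2S)-7-hydroxy-5-methoxy-2-phenylchroman-6-yl]methyl}-5-methoxy-2-phenylchroman-7-ol
Conditions: H2 (1 atm), Pd/C (10%), EtOAc/MeOH, rt, stopped at full conversion
Reagents that add atoms: none
Why: Hydrogenolysis of the two aryl benzyl ethers; after step 15 the C2–O1 bond is only a cyclic benzylic ether, which is cleaved much more slowly than an O-benzyl group under neutral conditions, so the flavan rings and both stereocentres should survive.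

## Compound list

1 | 5-methoxyresorcinol (5-methoxybenzene-1,3-diol) | COc1cc(O)cc(O)c1 | starting material
2 | 1-methoxy-3,5-bis(methoxymethoxy)benzene | COCOc1cc(OC)cc(OCOC)c1 | intermediate
3 | [4-methoxy-2,6-bis(methoxymethoxy)phenyl]lithium | COCOc1cc(OC)cc(OCOC)c1[Li] | intermediate
4 | 4-methoxy-2,6-bis(methoxymethoxy)benzaldehyde | COCOc1cc(OC)cc(OCOC)c1C=O | intermediate
5 | 3-bromo-4-methoxy-2,6-bis(methoxymethoxy)benzaldehyde | COCOc1cc(OC)c(Br)c(OCOC)c1C=O | intermediate
6 | 4,6-dibromo-5-methoxybenzene-1,3-diol | COc1c(Br)c(O)cc(O)c1Br | intermediate
7 | 2,4-dibromo-3-methoxy-1,5-bis(methoxymethoxy)benzene | COCOc1cc(OCOC)c(Br)c(OC)c1Br | intermediate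
8 | [3-bromo-2-methoxy-4,6-bis(methoxymethoxy)phenyl]lithium | COCOc1cc(OCOC)c(Br)c(OC)c1[Li] | intermediate
9 | (±)-(3-bromo-2-methoxy-4,6-bis(methoxymethoxy)phenyl)(3-bromo-4-methoxy-2,6-bis(methoxymethoxy)phenyl)methanol | COCOc1cc(OCOC)c(Br)c(OC)c1C(O)c1c(OCOC)cc(OC)c(Br)c1OCOC | intermediate
10 | (3-bromo-2-methoxy-4,6-bis(methoxymethoxy)phenyl)(3-bromo-4-methoxy-2,6-bis(methoxymethoxy)phenyl)methane | COCOc1cc(OCOC)c(Br)c(OC)c1Cc1c(OCOC)cc(OC)c(Br)c1OCOC | intermediate
11 | dilithio species of 10 (lithium in place of both bromines) | COCOc1cc(OCOC)c([Li])c(OC)c1Cc1c(OCOC)cc(OC)c([Li])c1OCOC | intermediate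
12 | (3-formyl-2-methoxy-4,6-bis(methoxymethoxy)phenyl)(3-formyl-4-methoxy-2,6-bis(methoxymethoxy)phenyl)methane | COCOc1cc(OCOC)c(C=O)c(OC)c1Cc1c(OCOC)cc(OC)c(C=O)c1OCOC | intermediate
13 | (3-formyl-4,6-dihydroxy-2-methoxyphenyl)(3-formyl-2,6-dihydroxy-4-methoxyphenyl)methane | COc1c(C=O)c(O)cc(O)c1Cc1c(O)cc(OC)c(C=O)c1O | intermediate
14 | (6-benzyloxy-3-formyl-4-hydroxy-2-methoxyphenyl)(6-benzyloxy-3-formyl-2-hydroxy-4-methoxyphenyl)methane | COc1c(C=O)c(O)cc(OCc2ccccc2)c1Cc1c(OCc2ccccc2)cc(OC)c(C=O)c1O | intermediate
15 | (6-benzyloxy-4-hydroxy-2-methoxy-3-vinylphenyl)(6-benzyloxy-2-hydroxy-4-methoxy-3-vinylphenyl)methane | COc1c(C=C)c(O)cc(OCc2ccccc2)c1Cc1c(OCc2ccccc2)cc(OC)c(C=C)c1O | intermediate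
16 | (E)-cinnamyl alcohol | OC/C=C/c1ccccc1 | starting material
17 | methyl (E)-cinnamyl carbonate | COC(=O)OC/C=C/c1ccccc1 | intermediate
18 | dilithium bis(phenoxide) of 15 | COc1c(C=C)c([O-])cc(OCc2ccccc2)c1Cc1c(OCc2ccccc2)cc(OC)c(C=C)c1[O-].[Li+].[Li+] | intermediate
19 | (6-benzyloxy-2-methoxy-4-[(S)-1-phenylallyloxy]-3-vinylphenyl)(6-benzyloxy-4-methoxy-2-[(S)-1-phenylallyloxy]-3-vinylphenyl)methane | COc1c(C=C)c(O[C@@H](C=C)c2ccccc2)cc(OCc2ccccc2)c1Cc1c(OCc2ccccc2)cc(OC)c(C=C)c1O[C@@H](C=C)c1ccccc1 | intermediate
20 | (2S)-7-benzyloxy-8-{[(2S)-7-benzyloxy-5-methoxy-2-phenyl-2H-chromen-6-yl]methyl}-5-methoxy-2-phenyl-2H-chromene | COc1cc(OCc2ccccc2)c(Cc2c(OCc3ccccc3)cc3c(c2OC)C=C[C@@H](c2ccccc2)O3)c2c1C=C[C@@H](c1ccccc1)O2 | intermediate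
21 | (2S)-7-benzyloxy-8-{[(2S)-7-benzyloxy-5-methoxy-2-phenylchroman-6-yl]methyl}-5-methoxy-2-phenylchroman | COc1cc(OCc2ccccc2)c(Cc2c(OCc3ccccc3)cc3c(c2OC)CC[C@@H](c2ccccc2)O3)c2c1CC[C@@H](c1ccccc1)O2 | intermediate
22 | (2S)-8-{[(2S)-7-hydroxy-5-methoxy-2-phenylchroman-6-yl]methyl}-5-methoxy-2-phenylchroman-7-ol (CNP0178097.1) | COc1cc(O)c(Cc2c(O)cc3c(c2OC)CC[C@@H](c2ccccc2)O3)c2c1CC[C@@H](c1ccccc1)O2 | target

## Step count and risks

Total: 16 steps. Longest linear sequence: 13 steps (1, 2, 3, 6, 7, 8, 9, 10, 11, 13, 14, 15, 16). Steps 4 and 5 (ring B) and step 12 (carbonate) are side branches.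

Step 13 (key step). The etherification may stall after the first phenoxide, because the unit A phenoxide lies between a vinyl group and the bridge. Attack at the unsubstituted allyl terminus, C-allylation of the electron-rich rings, or slow re-ionisation of the product by the catalyst would lower regio- and enantiopurity. The fallback keeps the O1–C2 bond as the strategic bond but forms it by intramolecular displacement. It sets out from 14. Olefination with (benzoylmethylene)triphenylphosphorane in hot toluene should give the bis-enone (6-benzyloxy-4-hydroxy-2-methoxy-3-[(E)-3-oxo-3-phenylprop-1-enyl]phenyl)(6-benzyloxy-2-hydroxy-4-methoxy-3-[(E)-3-oxo-3-phenylprop-1-enyl]phenyl)methane F1. Hydrogenation of the two enone C=C bonds with H2 and RhCl(PPh3)3, which spares benzyl ethers, would give the diketone F2. Corey–Bakshi–Shibata reduction with the (S)-methyl oxazaborolidine and BH3·SMe2 would give the (R,R)-diol F3. A double intramolecular Mitsunobu etherification (PPh3, diisopropyl azodicarboxylate) closes both pyran rings with inversion and rejoins the route at 21.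

Step 4. Bromination may also occur at C2, between the two hydroxyls, or run on to the tribromide, giving a mixture of isomers. The fallback replaces selective bromination by exhaustive bromination and selective removal. It sets out from 1. Three equivalents of NBS give 2,4,6-tribromo-5-methoxybenzene-1,3-diol F4, in which regiochemistry is no longer a question. Protection with MOMCl gives 1,3,5-tribromo-2-methoxy-4,6-bis(methoxymethoxy)benzene F5. One equivalent of n-BuLi at -78 °C should exchange the bromine between the two acetal ethers, where the aryllithium is chelated from both sides, and methanol quenches it to rejoin the route at 7.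

Step 7. The acid may cleave some methoxymethyl ethers, or the very electron-rich diarylmethane may be protonated at the bridge-bearing carbons and fragment. The fallback gives up on keeping the acetals. It sets out from 9: reduction with Et3SiH and excess CF3CO2H, followed by HCl in methanol, gives the tetraphenol (3-bromo-4,6-dihydroxy-2-methoxyphenyl)(3-bromo-2,6-dihydroxy-4-methoxyphenyl)methane F6. Fourfold reprotection with NaH and MOMCl rejoins the route at 10.

Step 8. Proton transfer from the bridge CH2 to the aryllithium centres, or incomplete second exchange, would give reduced or mono-formylated material. The fallback avoids organolithium species. It sets out from 10: double Suzuki coupling with potassium vinyltrifluoroborate (PdCl2(dppf), Cs2CO3, THF/H2O, 80 °C) gives the divinyl compound (2-methoxy-4,6-bis(methoxymethoxy)-3-vinylphenyl)(4-methoxy-2,6-bis(methoxymethoxy)-3-vinylphenyl)methane F7. Lemieux–Johnson cleavage (OsO4 cat., NaIO4, 2,6-lutidine, dioxane/H2O) of both alkenes rejoins the route at 12.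

Step 11. Methylenation of the phenoxide-deactivated, doubly ortho-substituted aldehydes may be slow, and the electron-rich ortho-vinylphenol may oligomerise during isolation. The fallback changes the order of events so that no free vinylphenol is ever handled. It sets out from 14, which is etherified under the conditions of step 13 to the dialdehyde (6-benzyloxy-3-formyl-2-methoxy-4-[(S)-1-phenylallyloxy]phenyl)(6-benzyloxy-3-formyl-4-methoxy-2-[(S)-1-phenylallyloxy]phenyl)methane F8. Wittig methylenation of the now non-phenolic aldehydes rejoins the route at 19. The price is a less nucleophilic, formyl-stabilised phenoxide in the iridium step.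

## Further compounds

F1 | step 13 | (6-benzyloxy-4-hydroxy-2-methoxy-3-[(E)-3-oxo-3-phenylprop-1-enyl]phenyl)(6-benzyloxy-2-hydroxy-4-methoxy-3-[(E)-3-oxo-3-phenylprop-1-enyl]phenyl)methane | COc1c(/C=C/C(=O)c2ccccc2)c(O)cc(OCc2ccccc2)c1Cc1c(OCc2ccccc2)cc(OC)c(/C=C/C(=O)c2ccccc2)c1O
F2 | step 13 | (6-benzyloxy-4-hydroxy-2-methoxy-3-(3-oxo-3-phenylpropyl)phenyl)(6-benzyloxy-2-hydroxy-4-methoxy-3-(3-oxo-3-phenylpropyl)phenyl)methane | COc1c(CCC(=O)c2ccccc2)c(O)cc(OCc2ccccc2)c1Cc1c(OCc2ccccc2)cc(OC)c(CCC(=O)c2ccccc2)c1O
F3 | step 13 | (6-benzyloxy-4-hydroxy-3-[(R)-3-hydroxy-3-phenylpropyl]-2-methoxyphenyl)(6-benzyloxy-2-hydroxy-3-[(R)-3-hydroxy-3-phenylpropyl]-4-methoxyphenyl)methane | COc1c(CC[C@@H](O)c2ccccc2)c(O)cc(OCc2ccccc2)c1Cc1c(OCc2ccccc2)cc(OC)c(CC[C@@H](O)c2ccccc2)c1O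
F4 | step 4 | 2,4,6-tribromo-5-methoxybenzene-1,3-diol | COc1c(Br)c(O)c(Br)c(O)c1Br
F5 | step 4 | 1,3,5-tribromo-2-methoxy-4,6-bis(methoxymethoxy)benzene | COCOc1c(Br)c(OCOC)c(Br)c(OC)c1Br
F6 | step 7 | (3-bromo-4,6-dihydroxy-2-methoxyphenyl)(3-bromo-2,6-dihydroxy-4-methoxyphenyl)methane | COc1c(Br)c(O)cc(O)c1Cc1c(O)cc(OC)c(Br)c1O
F7 | step 8 | (2-methoxy-4,6-bis(methoxymethoxy)-3-vinylphenyl)(4-methoxy-2,6-bis(methoxymethoxy)-3-vinylphenyl)methane | COCOc1cc(OCOC)c(C=C)c(OC)c1Cc1c(OCOC)cc(OC)c(C=C)c1OCOC
F8 | step 11 | (6-benzyloxy-3-formyl-2-methoxy-4-[(S)-1-phenylallyloxy]phenyl)(6-benzyloxy-3-formyl-4-methoxy-2-[(S)-1-phenylallyloxy]phenyl)methane | COc1c(C=O)c(O[C@@H](C=C)c2ccccc2)cc(OCc2ccccc2)c1Cc1c(OCc2ccccc2)cc(OC)c(C=O)c1O[C@@H](C=C)c1ccccc1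
A1 | alternative 1 | bis[(R)-3-(tert-butyldimethylsilyloxy)-3-phenylprop-1-enyl] diarylmethane with C8a–O methoxymethyl and C7–O benzyl ethers (alkene geometry mixed) | COCOc1c(C=C[C@@H](O[Si](C)(C)C(C)(C)C)c2ccccc2)c(OC)cc(OCc2ccccc2)c1Cc1c(OCc2ccccc2)cc(OCOC)c(C=C[C@@H](O[Si](C)(C)C(C)(C)C)c2ccccc2)c1OC
A2 | alternative 1 | (S)-2-(tert-butyldimethylsilyloxy)-2-phenylacetaldehyde | O=C[C@@H](O[Si](C)(C)C(C)(C)C)c1ccccc1
A3 | alternative 1 | bis(triphenylphosphoniomethyl) diarylmethane core, dibromide | COCOc1c(C[P+](c2ccccc2)(c2ccccc2)c2ccccc2)c(OC)cc(OCc2ccccc2)c1Cc1c(OCc2ccccc2)cc(OCOC)c(C[P+](c2ccccc2)(c2ccccc2)c2ccccc2)c1OC.[Br-].[Br-]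
A4 | alternative 2 | ring-open unit A phenol (C8a–OH free, C7–O triisopropylsilyl, (R)-silyloxy side chain) carrying complete unit B | COc1cc(O[Si](C(C)C)(C(C)C)C(C)C)c(Cc2c(O[Si](C(C)C)(C(C)C)C(C)C)cc3c(c2OC)CC[C@@H](c2ccccc2)O3)c(O)c1CC[C@@H](O[Si](C)(C)C(C)(C)C)c1ccccc1
A5 | alternative 2 | 4-[(R)-3-(tert-butyldimethylsilyloxy)-3-phenylpropyl]-3-methoxycyclobut-2-en-1-one | COC1=CC(=O)C1CC[C@@H](O[Si](C)(C)C(C)(C)C)c1ccccc1
A6 | alternative 2 | (2S)-5-methoxy-2-phenyl-7-(triisopropylsilyloxy)-6-[3-(triisopropylsilyloxy)prop-2-ynyl]chroman | CC(C)[Si](OC#CCc1c(O[Si](C(C)C)(C(C)C)C(C)C)cc2c(c1OC)CC[C@@H](c1ccccc1)O2)(C(C)C)C(C)C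
A7 | alternative 3 | (2S,2'S)-6,8'-methylene-linked bis(7-benzyloxy-5-methoxyflavanone) | COc1cc(OCc2ccccc2)c(Cc2c(OCc3ccccc3)cc3c(c2OC)C(=O)C[C@@H](c2ccccc2)O3)c2c1C(=O)C[C@@H](c1ccccc1)O2
A8 | alternative 3 | 6,8'-methylene-linked bis(7-benzyloxy-5-methoxychromone) | COc1cc(OCc2ccccc2)c(Cc2c(OCc3ccccc3)cc3c(c2OC)C(=O)C=CO3)c2c1C(=O)C=CO2
A9 | alternative 3 | phenylboronic acid | OB(O)c1ccccc1
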